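**Retrosynthetic overview**
1. Numbering follows the SMILES: C1 exocyclic CH2; ring A = C2–C7 (Br on C5, CMe2 = C6); spiro C7; ring B = C7–C12 (Cl and Me on C10, Br on C11). The strategy rests on C7 lying between C2 and C12 with C10 across ring B, so an oxygen spanning C2 and C10 makes O–C2=C7 plus C10–C11=C12 an allyl vinyl ether.
2. Target ⇒ C1 methylenation, oxidation, BCl3 ether opening, bromoetherification tethered through the C2 hydroxyl, reduction ⇒ spiro ketone carrying the C10=C11 alkene.
3. Spiro ketone ⇒ [3,3] Claisen ring contraction (C7–C12 made, O–C10 broken) ⇒ ring A-fused (10S)-2-methyl-2-vinyl dihydropyran.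
4. Dihydropyran ⇒ its C10 methyl ester (vinyl built last from CO2Me) ⇒ cyclodehydration of a δ-hydroxy ketone ⇒ radical conjugate addition of a chiral-pool C9–C11 iodide to the ring A α-methylene ketone (C8 from formaldehyde).
5. Ring A ⇒ stereospecific bromonium cyclisation of an acyclic bromochloro keto ester ⇒ enantioselective bromochlorination of prenol and γ-alkylation of allyl acetoacetate. Ring order: ring A, pyran ring, ring B.

Key step: step 10

Remarks on the chemistry:
- Locants C1–C12 in the Why lines are the target numbering above.
- C7 of the keto ester and of the hydroxy ketone is epimerisable and becomes sp2 in the enol ether; the C2 carbinol made after the key step is reoxidised. Both are carried as mixtures and drawn without configuration.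
- (2R)-3-Bromo-2-hydroxy-2-methylpropanoic acid is assumed to be purchased enantiopure. The Schiff-base ligand of step 1 is a separately prepared catalyst component.

Step 1
Reactants: 1 3-methylbut-2-en-1-ol
Product: 2 (2R)-2-bromo-3-chloro-3-methylbutan-1-ol
Conditions: NBS, ClTi(OiPr)3, chiral tridentate Schiff-base ligand 2-[(3,5-di-tert-butyl-2-hydroxybenzylidene)amino]-3,3-dimethyl-1,1-diphenylbutan-1-ol (20 mol %, the enantiomer that gives the 2R product), hexanes, −20 °C
Reagents that add atoms: N-bromosuccinimide O=C1CCC(=O)N1Br; chlorotitanium triisopropoxide CC(C)O[Ti](Cl)(OC(C)C)OC(C)C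
Why: Catalytic enantioselective bromochlorination of an allylic alcohol: the titanium-bound alkoxide and ligand direct bromonium formation to one alkene face and chloride opens it anti at the tertiary carbon, so the catalyst sets the bromine-bearing carbon (C5) as R.

Step 2
Reactants: 2 (2R)-2-bromo-3-chloro-3-methylbutan-1-ol
Product: 3 (2R)-2-bromo-3-chloro-3-methylbutyl trifluoromethanesulfonate
Conditions: Tf2O, 2,6-lutidine, CH2Cl2, −78 °C; used crude
Reagents that add atoms: trifluoromethanesulfonic anhydride O=S(=O)(OS(=O)(=O)C(F)(F)F)C(F)(F)F
Why: Sulfonylation of the primary hydroxyl at low temperature gives a leaving group reactive enough for SN2 next to a branched carbon; the stereocentre is not involved.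

Step 3
Reactants: 4 prop-2-enyl 3-oxobutanoate, 3 (2R)-2-bromo-3-chloro-3-methylbutyl trifluoromethanesulfonate
Product: 5 prop-2-enyl (6R)-6-bromo-7-chloro-7-methyl-3-oxooctanoate
Conditions: NaH, THF, 0 °C; n-BuLi, 0 °C; then 3, −78 → −40 °C; AcOH quench at −78 °C
Reagents that add atoms: none
Why: γ-Alkylation of the acetoacetate dianion: the terminal carbanion is the more nucleophilic site and displaces the primary triflate by SN2 (forming C3–C4), and the cold acidic quench keeps the product enolate from attacking the secondary bromide.

Step 4
Reactants: 5 prop-2-enyl (6R)-6-bromo-7-chloro-7-methyl-3-oxooctanoate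
Product: 6 prop-2-enyl (3R)-3-bromo-2,2-dimethyl-6-oxocyclohexane-1-carboxylate
Conditions: (CF3)2CHOH (0.02 M), rt; NaHCO3 work-up
Reagents that add atoms: none
Why: Stereospecific solvolytic bromonium (cation–olefin type) cyclisation: ionisation of the tertiary chloride in the ionising, weakly nucleophilic solvent is assisted by the vicinal bromine, and the configurationally defined bromonium ion is opened at C6 by the α-carbon of the keto-ester enol in a chair-like 6-endo closure (an O-bound enol ether can re-ionise and drain to the C–C product), so ring A forms with C5 unchanged as R.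

Step 5
Reactants: 6 prop-2-enyl (3R)-3-bromo-2,2-dimethyl-6-oxocyclohexane-1-carboxylate
Product: 9 (4R)-4-bromo-3,3-dimethyl-2-methylidenecyclohexan-1-one, via keto acid 7 (not isolated), via Mannich acid 8 (not isolated)
Conditions: Pd(PPh3)4 (3 mol %), morpholine, THF, rt; then 37% aq. CH2O, AcOH, rt → 40 °C; used directly
Reagents that add atoms: formaldehyde C=O
Why: Tsuji–Trost deallylation by zerovalent palladium with morpholine as allyl acceptor unmasks the β-keto acid, which undergoes decarboxylative Mannich methylenation (aminomethylation at C7, then loss of CO2 and amine), placing the exocyclic methylene regiospecifically on the hindered α-carbon without enolate chemistry that could displace the 1,3-related bromide.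

Step 6
Reactants: 10 (2R)-3-bromo-2-hydroxy-2-methylpropanoic acid
Product: 12 methyl (2R)-2-hydroxy-3-iodo-2-methylpropanoate, via glycidate 11 (not isolated)
Conditions: MeI, K2CO3, DMF, 0 °C → rt; then LiI, AcOH, rt
Reagents that add atoms: iodomethane CI; lithium iodide [Li+].[I-]
Why: Carboxylate O-methylation with Williamson closure of the bromohydrin gives the epoxy ester, which iodide opens by SN2 only at the CH2 carbon (the other epoxide carbon is quaternary and α to the ester); no bond to the chiral-pool stereocentre is touched, so its geometry is retained (2S in the epoxide, 2R in the iodohydrin by priority change only).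

Step 7
Reactants: 9 (4R)-4-bromo-3,3-dimethyl-2-methylidenecyclohexan-1-one, 12 methyl (2R)-2-hydroxy-3-iodo-2-methylpropanoate
Product: 13 methyl (2S)-4-[(3R)-3-bromo-2,2-dimethyl-6-oxocyclohexyl]-2-hydroxy-2-methylbutanoate
Conditions: 12 (2 equiv), Bu3SnH (slow addition), Et3B (cat.), air, toluene, 0 °C → rt; KF work-up
Reagents that add atoms: none
Why: Giese radical conjugate addition: the tin radical abstracts iodine from the primary iodide far faster than bromine from the ring, the primary radical adds to the CH2 terminus of the α-methylene ketone (C8–C9) and the α-keto radical is reduced by Bu3SnH, giving a tertiary C7 without base and leaving the future C10 stereocentre untouched (2S by priority change only).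

Step 8
Reactants: 13 methyl (2S)-4-[(3R)-3-bromo-2,2-dimethyl-6-oxocyclohexyl]-2-hydroxy-2-methylbutanoate
Product: 14 methyl (2S,6R)-6-bromo-2,5,5-trimethyl-3,4,5,6,7,8-hexahydro-2H-chromene-2-carboxylate
Conditions: p-TsOH·H2O (10 mol %), toluene, 4 Å molecular sieves, 80–110 °C
Reagents that add atoms: none
Why: Acid-catalysed cyclodehydration of the δ-hydroxy ketone (hemiketal, then loss of water toward the more substituted α-carbon) should give the thermodynamically preferred tetrasubstituted ring-fusion enol ether; the carbinol carbon is α to an ester and does not ionise, so C10 is safe under acid.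

Step 9
Reactants: 14 methyl (2S,6R)-6-bromo-2,5,5-trimethyl-3,4,5,6,7,8-hexahydro-2H-chromene-2-carboxylate
Product: 16 (2S,6R)-6-bromo-2-ethenyl-2,5,5-trimethyl-3,4,5,6,7,8-hexahydro-2H-chromene, via aldehyde 15 (not isolated)
Conditions: iBu2AlH (1.1 equiv), CH2Cl2, −78 °C; then Ph3P=CH2 (from Ph3PCH3Br and KN(SiMe3)2), THF, −78 °C → rt
Reagents that add atoms: methyltriphenylphosphonium bromide C[P+](c1ccccc1)(c1ccccc1)c1ccccc1.[Br-]
Why: Partial reduction of the α-alkoxy ester (chelated aluminium hemiacetal) followed by Wittig methylenation of the non-enolisable aldehyde builds the vinyl group last and without acid, so the acid-labile tertiary allylic ether never meets acid; C10 is not touched.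

Step 10
Reactants: 16 (2S,6R)-6-bromo-2-ethenyl-2,5,5-trimethyl-3,4,5,6,7,8-hexahydro-2H-chromene
Product: 17 (4R,6R)-4-bromo-5,5,9-trimethylspiro[5.5]undec-8-en-1-one
Conditions: degassed toluene (0.01 M), 2,6-di-tert-butyl-4-methylpyridine (0.2 equiv), silylated sealed tube, 190 °C
Reagents that add atoms: none
Why: Thermal [3,3]-sigmatropic (Claisen) rearrangement: the enol ether O–C2=C7 and the allyl unit C10–C11=C12 reorganise in one suprafacial step through the boat-like transition state that the dihydropyran imposes, making C7–C12 and the C2 carbonyl while O–C10 breaks and C10=C11 forms. It belongs to the known class of Claisen rearrangements of 2-alkenyl-3,4-dihydro-2H-pyrans to 4-acylcyclohexenes. Ring B (C7–C8–C9–C10–C11–C12) closes by this pericyclic ring contraction, the six-membered ether ring being traded for a six-membered carbocycle, so the bond to the fully substituted C7 next to the gem-dimethyl carbon forms intramolecularly. The new quaternary spiro stereocentre C7 is set by chirality transfer from C10: the vinyl group can reach only the face of C7 on which the O–C10 bond holds it, so the 10S ether gives the spiro arrangement of the target (descriptor R in the ketone), on the face cis to the C5 bromide. The step needs stereospecificity (no heterolysis of the tertiary allylic ether, no retro-hetero-Diels–Alder and recombination) and the enol ether double bond at C2=C7; acid-free buffered conditions at the lowest workable temperature should secure the first and the tetrasubstituted enol ether from step 8 the second. Reaction through the ring A half-chair with axial bromine keeps the attacked face clear of the pseudo-axial C6 methyl.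

Step 11
Reactants: 17 (4R,6R)-4-bromo-5,5,9-trimethylspiro[5.5]undec-8-en-1-one
Product: 18 (4R,6R)-4-bromo-5,5,9-trimethylspiro[5.5]undec-8-en-1-ol
Conditions: NaBH4, MeOH, 0 °C → rt
Reagents that add atoms: none
Why: Hydride reduction of the hindered ketone provides the C2 hydroxyl that serves as internal nucleophile; either C2 epimer can reach C10 and the centre is reoxidised later, so its configuration is immaterial.

Step 12
Reactants: 18 (4R,6R)-4-bromo-5,5,9-trimethylspiro[5.5]undec-8-en-1-ol
Product: 19 3,12-dibromo-2,2,8-trimethyl-7-oxatricyclo[6.2.2.0(1,6)]dodecane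
Conditions: NBS, NaHCO3, CH2Cl2, 0 °C, dark
Reagents that add atoms: N-bromosuccinimide O=C1CCC(=O)N1Br
Why: Bromoetherification: the bromonium ion on the trisubstituted alkene is captured intramolecularly by the C2 hydroxyl at the tertiary C10 (Markovnikov, giving a 2-oxabicyclo[2.2.2]octane as in cineole-type cyclisations), so oxygen enters C10 on the C2 face and bromine is forced onto C11 anti to it (11S).

Step 13
Reactants: 19 3,12-dibromo-2,2,8-trimethyl-7-oxatricyclo[6.2.2.0(1,6)]dodecane
Product: 20 (4R,6R,8S,9S)-4,8-dibromo-9-chloro-5,5,9-trimethylspiro[5.5]undecan-1-ol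
Conditions: BCl3, CH2Cl2, −78 → −20 °C; aq. NaHCO3
Reagents that add atoms: boron trichloride ClB(Cl)Cl
Why: Lewis-acid ether cleavage: BCl3 coordinates the bridging oxygen, the tertiary C10–O bond ionises with participation of the antiperiplanar C11 bromine, and chloride opens the bromonium ion at C10 from the face the oxygen occupied, so the tertiary chloride forms with net retention (10S) and trans to bromine.

Step 14
Reactants: 20 (4R,6R,8S,9S)-4,8-dibromo-9-chloro-5,5,9-trimethylspiro[5.5]undecan-1-ol
Product: 21 (4R,6R,8S,9S)-4,8-dibromo-9-chloro-5,5,9-trimethylspiro[5.5]undecan-1-one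
Conditions: Dess–Martin periodinane, NaHCO3, CH2Cl2, rt
Reagents that add atoms: none
Why: Dess–Martin oxidation returns the C2 ketone under neutral conditions that spare the secondary and tertiary halides.

Step 15
Reactants: 21 (4R,6R,8S,9S)-4,8-dibromo-9-chloro-5,5,9-trimethylspiro[5.5]undecan-1-one
Product: 22 (4R,6S,8S,9S)-4,8-dibromo-9-chloro-5,5,9-trimethyl-1-methylidenespiro[5.5]undecane
Conditions: Cp2TiMe2 (3 equiv), toluene–THF, 65 °C, dark
Reagents that add atoms: dimethyltitanocene C[Ti](C)(C1C=CC=C1)C1C=CC=C1
Why: Petasis methylenation: the titanium methylidene formed thermally from Cp2TiMe2 is non-basic and small enough for the hindered ketone next to the spiro centre, and it avoids the enolisation-driven cyclopropane formation or reductive loss of the vicinal halides that ylide or zinc reagents could cause.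

**Compound list**
1 | 3-methylbut-2-en-1-ol | CC(C)=CCO | starting material
2 | (2R)-2-bromo-3-chloro-3-methylbutan-1-ol | OC[C@@H](Br)C(C)(C)Cl | intermediate
3 | (2R)-2-bromo-3-chloro-3-methylbutyl trifluoromethanesulfonate | O=S(=O)(OC[C@@H](Br)C(C)(C)Cl)C(F)(F)F | intermediate
4 | prop-2-enyl 3-oxobutanoate | CC(=O)CC(=O)OCC=C | starting material
5 | prop-2-enyl (6R)-6-bromo-7-chloro-7-methyl-3-oxooctanoate | C=CCOC(=O)CC(=O)CC[C@@H](Br)C(C)(C)Cl | intermediate
6 | prop-2-enyl (3R)-3-bromo-2,2-dimethyl-6-oxocyclohexane-1-carboxylate (C1 epimers and enol) | C=CCOC(=O)C1C(=O)CC[C@@H](Br)C1(C)C | intermediate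
7 | (3R)-3-bromo-2,2-dimethyl-6-oxocyclohexane-1-carboxylic acid (morpholinium salt in the flask) | OC(=O)C1C(=O)CC[C@@H](Br)C1(C)C | intermediate
8 | (3R)-3-bromo-2,2-dimethyl-1-(morpholin-4-ylmethyl)-6-oxocyclohexane-1-carboxylic acid | OC(=O)C1(CN2CCOCC2)C(=O)CC[C@@H](Br)C1(C)C | intermediate
9 | (4R)-4-bromo-3,3-dimethyl-2-methylidenecyclohexan-1-one | C=C1C(=O)CC[C@@H](Br)C1(C)C | intermediate
10 | (2R)-3-bromo-2-hydroxy-2-methylpropanoic acid | OC(=O)[C@](O)(C)CBr | starting material
11 | methyl (2S)-2-methyloxirane-2-carboxylate | COC(=O)[C@]1(C)CO1 | intermediate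
12 | methyl (2R)-2-hydroxy-3-iodo-2-methylpropanoate | COC(=O)[C@](O)(C)CI | intermediate
13 | methyl (2S)-4-[(3R)-3-bromo-2,2-dimethyl-6-oxocyclohexyl]-2-hydroxy-2-methylbutanoate (ring C1 epimers) | COC(=O)[C@](O)(C)CCC1C(=O)CC[C@@H](Br)C1(C)C | intermediate
14 | methyl (2S,6R)-6-bromo-2,5,5-trimethyl-3,4,5,6,7,8-hexahydro-2H-chromene-2-carboxylate | COC(=O)[C@]1(C)CCC2=C(O1)CC[C@@H](Br)C2(C)C | intermediate
15 | (2S,6R)-6-bromo-2,5,5-trimethyl-3,4,5,6,7,8-hexahydro-2H-chromene-2-carbaldehyde | O=C[C@]1(C)CCC2=C(O1)CC[C@@H](Br)C2(C)C | intermediate
16 | (2S,6R)-6-bromo-2-ethenyl-2,5,5-trimethyl-3,4,5,6,7,8-hexahydro-2H-chromene | C=C[C@]1(C)CCC2=C(O1)CC[C@@H](Br)C2(C)C | intermediate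
17 | (4R,6R)-4-bromo-5,5,9-trimethylspiro[5.5]undec-8-en-1-one | O=C1CC[C@@H](Br)C(C)(C)[C@]12CCC(C)=CC2 | intermediate
18 | (4R,6R)-4-bromo-5,5,9-trimethylspiro[5.5]undec-8-en-1-ol (C1 epimers) | OC1CC[C@@H](Br)C(C)(C)[C@]12CCC(C)=CC2 | intermediate
19 | 3,12-dibromo-2,2,8-trimethyl-7-oxatricyclo[6.2.2.0(1,6)]dodecane (configuration as in the SMILES; C6 epimers) | C[C@]12CC[C@]3(C[C@@H]1Br)C(O2)CC[C@@H](Br)C3(C)C | intermediate
20 | (4R,6R,8S,9S)-4,8-dibromo-9-chloro-5,5,9-trimethylspiro[5.5]undecan-1-ol (C1 epimers) | OC1CC[C@@H](Br)C(C)(C)[C@]12CC[C@](C)(Cl)[C@@H](Br)C2 | intermediate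
21 | (4R,6R,8S,9S)-4,8-dibromo-9-chloro-5,5,9-trimethylspiro[5.5]undecan-1-one | O=C1CC[C@@H](Br)C(C)(C)[C@]12CC[C@](C)(Cl)[C@@H](Br)C2 | intermediate
22 | (4R,6S,8S,9S)-4,8-dibromo-9-chloro-5,5,9-trimethyl-1-methylidenespiro[5.5]undecane | C=C1CC[C@@H](Br)C(C)(C)[C@]12CC[C@](C)(Cl)[C@@H](Br)C2 | target

**Totals**
Total step count: 15. Longest linear sequence: 14 (steps 1–5 and 7–15; step 6 is a one-step branch).

**Steps most likely to fail**

Step 10. The rearrangement needs a boat transition state and makes a quaternary carbon next to a quaternary carbon, so it may be slow at temperatures the substrate tolerates. At higher temperature the tertiary allylic C–O bond may ionise or the ring may fragment by retro-hetero-Diels–Alder reaction and recombine, which would erode the chirality transfer; thermal loss of HBr is a further drain.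

Step 4. The ketone oxygen may outrun the enol carbon in opening the bromonium ion, leaving an O-cyclised enol ether that does not revert. Bromonium transfer between molecules could also lower the enantiomeric purity. Fallback: the nucleophile is changed. Compound 5 is converted with HC(OMe)3, p-TsOH (cat.), MeOH at rt into its methyl enol ether prop-2-enyl (2E,6R)-6-bromo-7-chloro-3-methoxy-7-methyloct-2-enoate F1, whose oxygen is blocked so that only C7 can attack. Solvolysis of F1 in (CF3)2CHOH and aqueous work-up (loss of methanol from the oxocarbenium ion) rejoins the route at 6.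

Step 13. The Lewis acid may cause elimination from the C10 cation, opening without bromine participation (loss of configuration at C10), or chloride attack at C11 with bromine migration.

Further compounds
F1 | step 4 | prop-2-enyl (2E,6R)-6-bromo-7-chloro-3-methoxy-7-methyloct-2-enoate | C=CCOC(=O)/C=C(/OC)CC[C@@H](Br)C(C)(C)Cl
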